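**Retrosynthetic overview**
1. The stilbene C=C is made last by a Mizoroki–Heck union of the 8-vinylflavan 10 (rings B, C, D) with the ring-A aryl iodide 15; ring A comes from 2,6-dimethoxytoluene by C–H borylation/oxidation and iodination.
2. The C8 vinyl group of 10 is put on the finished flavan 8 by C8 bromination and Suzuki–Miyaura vinylation.
3. Pyran ring C of 8 is closed by forming the C2–C3 bond in an enantioconvergent, catalyst-controlled reductive Prins cyclization of the racemic acyclic mixed acetal 5 (from aldehyde 1 and benzaldehyde dimethyl acetal 2); one operation makes ring C, the C2 stereocentre and the C4 methylene.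
4. Enabling feature: on ring B, C4a stands ortho to O1 and to the C5 methoxy group and para to the C7 methoxy group, so a vinyl group on C4a is a strong π-nucleophile at its terminal carbon (C3) and C4 can hold the cation until hydride arrives, while O1 carries C2 as an oxocarbenium ion.
5. Ring order: rings A, B and D are bought as benzenes; ring C is formed in step 3; ring A is joined in step 9.

Key step: step 3

Remark on naming: chroman numbering (O1, C2, C3, C4, C4a, C5 to C8, C8a) is used throughout; ring A = phenol ring of the stilbene, ring B = benzo ring of the chroman, ring C = pyran ring, ring D = 2-phenyl ring. The target is the (2S,E) isomer.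
Assumption: the sense of asymmetric induction in step 3 cannot be predicted with certainty; the catalyst enantiomer that leads to the drawn configuration would be found by a test reaction.

Step 1
Reactants: 1 2-hydroxy-4,6-dimethoxybenzaldehyde; 2 benzaldehyde dimethyl acetal
Product: 4 rac-2,4-dimethoxy-6-[methoxy(phenyl)methoxy]benzaldehyde, via α-chlorobenzyl methyl ether 3 (not isolated)
Conditions: 2, AcCl, ZnBr2 (0.01 mol %), toluene, 23 °C; then added to 1, NaH, THF–DMF, 0 to 23 °C; chromatography on Et3N-treated silica
Reagents that add atoms: none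
Why: Williamson-type O-alkylation of the sodium phenoxide of 1 with an α-chloro ether, the chemistry of methoxymethyl protection; 3 is made by the known ZnBr2-catalysed exchange of one methoxy group of 2 with acetyl chloride, and the new acetal centre is racemic, which is of no consequence because step 3 ionises it.

Step 2
Reactants: 4 rac-2,4-dimethoxy-6-[methoxy(phenyl)methoxy]benzaldehyde
Product: 5 rac-2-ethenyl-1,5-dimethoxy-3-[methoxy(phenyl)methoxy]benzene
Conditions: Ph3PCH3Br, KOtBu, THF, 0 to 23 °C
Reagents that add atoms: methyltriphenylphosphonium bromide, C[P+](c1ccccc1)(c1ccccc1)c1ccccc1.[Br-]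
Why: Wittig methylenation of a non-enolisable aldehyde; the mixed acetal is stable to the basic ylide and the product is a 2,4,6-trialkoxystyrene of a known, isolable type.

Step 3
Reactants: 5 rac-2-ethenyl-1,5-dimethoxy-3-[methoxy(phenyl)methoxy]benzene
Product: 8 (2S)-5,7-dimethoxy-2-phenylchroman, via aryloxocarbenium ion 6 (not isolated), via flavan-4-yl cation 7 (not isolated)
Conditions: IDPi acid {[3,3'-Ar2-BINOL-O2P(=NSO2CF3)]2NH, Ar = 3,5-(CF3)2C6H3} (5 mol % of the enantiomer that delivers 2S, pre-stirred with Et3SiH at 23 °C), Et3SiH (5 equiv), toluene, −60 °C, slow addition of 5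
Reagents that add atoms: none
Why: Proposed new method: Et3SiH silylates the acid (H2 lost) and the silylated catalyst strips the methoxy group of racemic 5 as Et3SiOMe, so that both enantiomers of 5 converge on the planar O1=C2 aryloxocarbenium ion 6, held as a contact ion pair by the chiral IDPi anion. The terminal carbon (future C3) of the C4a vinyl group, an enol-ether-like nucleophile because O1, the C5 methoxy and the C7 methoxy group all stand ortho or para to C4a, adds to C2 in a Prins-type 6-endo-trig closure that forms the C2–C3 bond and ring C and leaves the triply oxygen-stabilised flavan-4-yl cation 7. Hydride transfer from Et3SiH to C4 of 7 (ionic hydrogenation) gives the C4 methylene of 8 and returns the silylium form of the catalyst. The closest known reaction types are the IDPi-catalysed asymmetric Prins cyclization, silylium-based asymmetric counter-anion-directed additions to oxocarbenium ions made from acetals, the Lewis-acid-triggered reaction of aryloxocarbenium ions with alkenes (oxa-Povarov reaction) and the silane reduction of benzylic cations. The C2 stereocentre is set in the C–C bond-forming step by the confined chiral anion, which shields one face of 6 (catalyst control; no stereocentre of the substrate survives ionisation). The step needs ionisation at the methoxy and not the aryloxy oxygen (the more basic, unhindered OMe oxygen should take the silyl group), ring closure before hydride reaches 6 (intramolecular attack by a very electron-rich alkene) and hydride capture of 7 before it alkylates another arene (excess silane, slow addition of 5), while proton loss from 7 to the flav-3-ene is harmless because reprotonation at C3 returns 7.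

Step 4
Reactants: 8 (2S)-5,7-dimethoxy-2-phenylchroman
Product: 9 (2S)-8-bromo-5,7-dimethoxy-2-phenylchroman
Conditions: N-bromosuccinimide (1.0 equiv), CH2Cl2, −78 to −20 °C, dark
Reagents that add atoms: N-bromosuccinimide, O=C1CCC(=O)N1Br
Why: Electrophilic aromatic bromination; in 5,7-dialkoxyflavans C8 (between O1 and the C7 methoxy group) is the established site of monobromination with N-bromosuccinimide, one equivalent at low temperature should hold back the 6,8-dibromide, and C2 is not touched.

Step 5
Reactants: 9 (2S)-8-bromo-5,7-dimethoxy-2-phenylchroman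
Product: 10 (2S)-8-ethenyl-5,7-dimethoxy-2-phenylchroman
Conditions: vinylboronic acid pinacol ester, Pd(OAc)2 (5 mol %), 2-dicyclohexylphosphino-2',6'-dimethoxybiphenyl (SPhos, 10 mol %), K3PO4, toluene–H2O, 90 °C
Reagents that add atoms: vinylboronic acid pinacol ester, C=CB1OC(C)(C)C(C)(C)O1
Why: Suzuki–Miyaura coupling; SPhos is known to promote coupling of electron-rich di-ortho-substituted aryl bromides, and the benzylic ether stereocentre C2 is inert to these conditions.

Step 6
Reactants: 11 1,3-dimethoxy-2-methylbenzene (2,6-dimethoxytoluene)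
Product: 13 3,5-dimethoxy-4-methylphenol, via arylboronic pinacol ester 12 (not isolated)
Conditions: [Ir(cod)(OMe)]2 (1.5 mol %), 4,4'-di-tert-butyl-2,2'-bipyridine (3 mol %), B2pin2 (0.55 equiv), THF, 80 °C; then Oxone (2KHSO5·KHSO4·K2SO4), acetone–H2O, 23 °C
Reagents that add atoms: potassium peroxymonosulfate, KHSO5 (active salt of Oxone), [K+].[O-]S(=O)(=O)OO
Why: Iridium-catalysed aromatic C–H borylation is sterically controlled and should select the only C–H bond of 11 without an ortho substituent (para to the methyl group), and oxidation of the C–B bond of 12 with KHSO5 in the same flask should give phenol 13 (one-pot C–H borylation/oxidation).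

Step 7
Reactants: 13 3,5-dimethoxy-4-methylphenol
Product: 14 2-iodo-3,5-dimethoxy-4-methylphenol
Conditions: N-iodosuccinimide (1.0 equiv), MeCN, 0 °C
Reagents that add atoms: N-iodosuccinimide, O=C1CCC(=O)N1I
Why: Electrophilic aromatic iodination of an activated phenol; the only two free ring positions are equivalent and both ortho to the hydroxyl group, so one equivalent of reagent should give a single monoiodide.

Step 8
Reactants: 14 2-iodo-3,5-dimethoxy-4-methylphenol
Product: 15 2-iodo-3,5-dimethoxy-4-methylphenyl acetate
Conditions: Ac2O, Et3N, 4-(dimethylamino)pyridine (5 mol %), CH2Cl2, 23 °C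
Reagents that add atoms: acetic anhydride, CC(=O)OC(C)=O
Why: Standard O-acetylation masks the phenol for the palladium step and is removed by mild methanolysis at the end.

Step 9
Reactants: 10 (2S)-8-ethenyl-5,7-dimethoxy-2-phenylchroman; 15 2-iodo-3,5-dimethoxy-4-methylphenyl acetate
Product: 17 2-{(E)-2-[(2S)-5,7-dimethoxy-2-phenylchroman-8-yl]ethenyl}-3,5-dimethoxy-4-methylphenol, via stilbene acetate 16 (not isolated)
Conditions: Pd(OAc)2 (5 mol %), P(o-tol)3 (12 mol %), Et3N, DMF, 100 °C; then K2CO3, MeOH, 23 °C; NH4Cl work-up
Reagents that add atoms: none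
Why: Mizoroki–Heck reaction: oxidative addition of aryl iodide 15, syn insertion at the unsubstituted terminus of styrene 10 and syn β-hydride elimination should give the E-stilbene 16, and K2CO3/MeOH transesterification in the same flask should free the phenol without touching C2.

**Compound list**
1 | 2-hydroxy-4,6-dimethoxybenzaldehyde | COc1cc(O)c(C=O)c(OC)c1 | starting material
2 | benzaldehyde dimethyl acetal | COC(OC)c1ccccc1 | starting material
3 | α-chlorobenzyl methyl ether, [chloro(methoxy)methyl]benzene, racemic | COC(Cl)c1ccccc1 | intermediate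
4 | rac-2,4-dimethoxy-6-[methoxy(phenyl)methoxy]benzaldehyde | COc1cc(OC(OC)c2ccccc2)c(C=O)c(OC)c1 | intermediate
5 | rac-2-ethenyl-1,5-dimethoxy-3-[methoxy(phenyl)methoxy]benzene | COc1cc(OC(OC)c2ccccc2)c(C=C)c(OC)c1 | intermediate
6 | (E)-benzylidene(2-ethenyl-3,5-dimethoxyphenyl)oxonium, aryloxocarbenium ion paired with the catalyst anion | COc1cc(/[O+]=C/c2ccccc2)c(C=C)c(OC)c1 | intermediate
7 | (2S)-5,7-dimethoxy-2-phenylchroman-4-ylium, flavan-4-yl cation paired with the catalyst anion | COc1cc(OC)c2c(c1)O[C@H](c1ccccc1)C[CH+]2 | intermediate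
8 | (2S)-5,7-dimethoxy-2-phenylchroman | COc1cc(OC)c2c(c1)O[C@H](c1ccccc1)CC2 | intermediate
9 | (2S)-8-bromo-5,7-dimethoxy-2-phenylchroman | COc1cc(OC)c2c(c1Br)O[C@H](c1ccccc1)CC2 | intermediate
10 | (2S)-8-ethenyl-5,7-dimethoxy-2-phenylchroman | COc1cc(OC)c2c(c1C=C)O[C@H](c1ccccc1)CC2 | intermediate
11 | 1,3-dimethoxy-2-methylbenzene (2,6-dimethoxytoluene) | COc1cccc(OC)c1C | starting material
12 | 2-(3,5-dimethoxy-4-methylphenyl)-4,4,5,5-tetramethyl-1,3,2-dioxaborolane | COc1cc(B2OC(C)(C)C(C)(C)O2)cc(OC)c1C | intermediate
13 | 3,5-dimethoxy-4-methylphenol | COc1cc(O)cc(OC)c1C | intermediate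
14 | 2-iodo-3,5-dimethoxy-4-methylphenol | COc1cc(O)c(I)c(OC)c1C | intermediate
15 | 2-iodo-3,5-dimethoxy-4-methylphenyl acetate | COc1cc(OC(C)=O)c(I)c(OC)c1C | intermediate
16 | 2-{(E)-2-[(2S)-5,7-dimethoxy-2-phenylchroman-8-yl]ethenyl}-3,5-dimethoxy-4-methylphenyl acetate | COc1cc(OC(C)=O)c(/C=C/c2c(OC)cc(OC)c3c2O[C@H](c2ccccc2)CC3)c(OC)c1C | intermediate
17 | 2-{(E)-2-[(2S)-5,7-dimethoxy-2-phenylchroman-8-yl]ethenyl}-3,5-dimethoxy-4-methylphenol | COc1cc(O)c(/C=C/c2c(OC)cc(OC)c3c2O[C@H](c2ccccc2)CC3)c(OC)c1C | target

**Step count and risks**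
Total step count: 9. Longest linear sequence: 6 steps (steps 1, 2, 3, 4, 5 and 9 from compound 1); the ring-A branch has 4 steps (6, 7, 8, 9).

Steps most likely to fail:

Step 3 (proposed new method). What may go wrong: loss of catalyst control through background ionisation by adventitious protic acid (racemic ring closure), hydride reduction of the oxocarbenium ion before it cyclises, or Friedel–Crafts capture of the C4 cation by electron-rich arenes (oligomers). Fallback with known chemistry, setting out from 1 and coming back at 8: Claisen–Schmidt condensation of 1 with acetophenone (KOH, EtOH–H2O) should give (E)-3-(2-hydroxy-4,6-dimethoxyphenyl)-1-phenylprop-2-en-1-one F1. Hydrogenation of the C=C bond (H2, 1 atm, Pd/C, EtOAc, stopped after one equivalent) should give 3-(2-hydroxy-4,6-dimethoxyphenyl)-1-phenylpropan-1-one F2. Asymmetric transfer hydrogenation of the aryl ketone (RuCl[(R,R)-TsDPEN](p-cymene), HCO2H–Et3N) is expected, by analogy with acetophenone-type ketones, to give 2-[(3R)-3-hydroxy-3-phenylpropyl]-3,5-dimethoxyphenol F3. Mitsunobu cyclization (PPh3, diisopropyl azodicarboxylate, THF, 0 °C) should then close ring C through O1–C2 with inversion and deliver (S)-flavan 8.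

Step 9. What may go wrong: slow migratory insertion between two di-ortho-substituted partners, so that reductive deiodination of 15 or oligomerisation of styrene 10 takes over. Fallback by carbonyl olefination, setting out from 9 and 13 and coming back at 17: bromine–lithium exchange on 9 (n-BuLi, THF, −78 °C) and quenching with DMF should give (2S)-5,7-dimethoxy-2-phenylchroman-8-carbaldehyde F4. Ortho-formylation of 13 (MgCl2, Et3N, paraformaldehyde, MeCN, reflux) should give 6-hydroxy-2,4-dimethoxy-3-methylbenzaldehyde F5, which NaBH4 in MeOH should reduce to 2-(hydroxymethyl)-3,5-dimethoxy-4-methylphenol F6. Heating F6 with PPh3·HBr in MeCN should give [(6-hydroxy-2,4-dimethoxy-3-methylphenyl)methyl]triphenylphosphonium bromide F7. Wittig reaction of F7 (LiN(SiMe3)2, 2.2 equiv, THF, −78 to 23 °C) with F4 should give the stilbene as a mixture of 17 and its (Z) isomer 2-{(Z)-2-[(2S)-5,7-dimethoxy-2-phenylchroman-8-yl]ethenyl}-3,5-dimethoxy-4-methylphenol F8. F8 would be isomerised to 17 with catalytic PhSSPh under visible light.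

Step 4. What may go wrong: attack at C6 competing with C8, and over-bromination to the 6,8-dibromide. Fallback that places the halogen before ring C exists, setting out from 1 and coming back at 9: amine-catalysed bromination of 1 (N-bromosuccinimide, i-Pr2NH 10 mol %, CH2Cl2, 0 °C), in which the hydroxyl group delivers bromine to its only free ortho position, should give 3-bromo-2-hydroxy-4,6-dimethoxybenzaldehyde F9. The conditions of step 1 should turn F9 into rac-3-bromo-4,6-dimethoxy-2-[methoxy(phenyl)methoxy]benzaldehyde F10, and those of step 2 into rac-2-bromo-4-ethenyl-1,5-dimethoxy-3-[methoxy(phenyl)methoxy]benzene F11. Under the conditions of step 3, F11 should cyclise directly to bromide 9, the bromine being inert to the silylium catalyst and the silane.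

**Further compounds**
F1 | step 3 | (E)-3-(2-hydroxy-4,6-dimethoxyphenyl)-1-phenylprop-2-en-1-one | COc1cc(O)c(/C=C/C(=O)c2ccccc2)c(OC)c1
F2 | step 3 | 3-(2-hydroxy-4,6-dimethoxyphenyl)-1-phenylpropan-1-one | COc1cc(O)c(CCC(=O)c2ccccc2)c(OC)c1
F3 | step 3 | 2-[(3R)-3-hydroxy-3-phenylpropyl]-3,5-dimethoxyphenol | COc1cc(O)c(CC[C@@H](O)c2ccccc2)c(OC)c1
F4 | step 9 | (2S)-5,7-dimethoxy-2-phenylchroman-8-carbaldehyde | COc1cc(OC)c2c(c1C=O)O[C@H](c1ccccc1)CC2
F5 | step 9 | 6-hydroxy-2,4-dimethoxy-3-methylbenzaldehyde | COc1cc(O)c(C=O)c(OC)c1C
F6 | step 9 | 2-(hydroxymethyl)-3,5-dimethoxy-4-methylphenol | COc1cc(O)c(CO)c(OC)c1C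
F7 | step 9 | [(6-hydroxy-2,4-dimethoxy-3-methylphenyl)methyl]triphenylphosphonium bromide | COc1cc(O)c(C[P+](c2ccccc2)(c2ccccc2)c2ccccc2)c(OC)c1C.[Br-]
F8 | step 9 | 2-{(Z)-2-[(2S)-5,7-dimethoxy-2-phenylchroman-8-yl]ethenyl}-3,5-dimethoxy-4-methylphenol | COc1cc(O)c(/C=C\c2c(OC)cc(OC)c3c2O[C@H](c2ccccc2)CC3)c(OC)c1C
F9 | step 4 | 3-bromo-2-hydroxy-4,6-dimethoxybenzaldehyde | COc1cc(OC)c(C=O)c(O)c1Br
F10 | step 4 | rac-3-bromo-4,6-dimethoxy-2-[methoxy(phenyl)methoxy]benzaldehyde | COc1cc(OC)c(C=O)c(OC(OC)c2ccccc2)c1Br
F11 | step 4 | rac-2-bromo-4-ethenyl-1,5-dimethoxy-3-[methoxy(phenyl)methoxy]benzene | COc1cc(OC)c(C=C)c(OC(OC)c2ccccc2)c1Br
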